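Ring C (C8, C9, C11–C14; cleistanthane numbering) is a 4-hydroperoxycyclohexa-2,5-dienone whose C12 carbonyl and C8 hydroperoxy carbon are para: the signature of a phenol that has added singlet oxygen. That phenol is disconnected across C12–C13 and C14–C8 to a ring-B-fused furan, whose ring oxygen spans C8 and C12, and but-2-ynal. One Lewis acid-promoted Diels–Alder reaction, followed in the same flask by opening of the oxygen bridge, builds the fully substituted arene. The furan comes from a cyclohexanone made by asymmetric conjugate addition and Michael trapping; Wittig methylenation and photooxygenation complete the route.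

Key step: step 6

Remark: cleistanthane numbering is used throughout (ring B = C5–C10, with the methyl and propanoate chain on C10 and the isopropenyl group on C5; ring C = C8, C9, C11–C14); but-2-ynal is assumed to be purchased.

Step 1
Reactants: 1 (2-methylcyclohex-2-en-1-one); 2 (isopropenylmagnesium bromide)
Product: 4 trimethyl{[(3R)-2-methyl-3-(prop-1-en-2-yl)cyclohex-1-en-1-yl]oxy}silane, via bromomagnesium enolate 3 (not isolated)
Conditions: 2 (1.3 equiv), CuBr·SMe2 (5 mol %), 1-[2-(diphenylphosphino)ferrocenyl]ethyldicyclohexylphosphine (6 mol %, enantiomer that gives 3R), t-BuOMe, −78 °C; then Me3SiCl, Et3N, −78 → 0 °C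
Reagents that add atoms: chlorotrimethylsilane, C[Si](C)(C)Cl
Why: Copper-catalysed asymmetric conjugate addition of the alkenyl Grignard reagent, in which the chiral ferrocenyl diphosphine–copper complex differentiates the enone faces to set C5, and O-silylation of the regiodefined magnesium enolate 3 locks the C9=C10 enol ether.

Step 2
Reactants: 4 (silyl enol ether); 5 (methyl acrylate)
Product: 7 methyl 3-[(1R,6R)-1-methyl-2-oxo-6-(prop-1-en-2-yl)cyclohexyl]propanoate, via lithium enolate 6 (not isolated)
Conditions: MeLi (1.05 equiv), THF, 0 °C; then 5 (1.1 equiv, slow addition), −78 °C; H2O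
Reagents that add atoms: none
Why: MeLi cleaves the O–Si bond to lithium enolate 6 without loss of regiochemistry, and its Michael addition to methyl acrylate should occur at C10 on the face anti to the adjacent isopropenyl group (pseudoaxial to relieve A(1,2) strain with the enolate methyl), so the quaternary centre forms with the propanoate chain trans and the methyl cis to isopropenyl.

Step 3
Reactants: 7 (keto ester)
Product: 9 methyl 3-[(1R,6R)-3-hydroxy-1-methyl-2-oxo-6-(prop-1-en-2-yl)cyclohexyl]propanoate (C8 epimers), via potassium enolate 8 (not isolated)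
Conditions: KN(SiMe3)2 (1.1 equiv), THF, −78 °C; 2-(benzenesulfonyl)-3-phenyloxaziridine, −78 °C; H2O
Reagents that add atoms: 2-(benzenesulfonyl)-3-phenyloxaziridine, O=S(=O)(c1ccccc1)N1OC1c1ccccc1
Why: Because C10 is quaternary the ketone can enolise only towards C8, and the potassium enolate is hydroxylated by the N-sulfonyloxaziridine (electrophilic enolate oxidation); the configuration of the new carbinol is irrelevant because C8 becomes sp2 in step 5.

Step 4
Reactants: 9 (α-hydroxy ketone); 10 (ethynylmagnesium bromide)
Product: 11 methyl 3-[(1R,6R)-2-ethynyl-2,3-dihydroxy-1-methyl-6-(prop-1-en-2-yl)cyclohexyl]propanoate (diastereomers at C8 and C9)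
Conditions: 10 (3 equiv), THF, −78 → −30 °C; H2O (pH 7 buffer) at −30 °C
Reagents that add atoms: none
Why: Chelation-assisted 1,2-addition of the small alkynyl Grignard reagent to the C9 ketone should be faster at low temperature than attack on the methyl ester or lactonisation of the new tertiary alkoxide; the configuration at C9 is again irrelevant.

Step 5
Reactants: 11 (alkynyl diol)
Product: 13 methyl 3-[(4R,5R)-4-methyl-5-(prop-1-en-2-yl)-4,5,6,7-tetrahydro-1-benzofuran-4-yl]propanoate, via hydroxydihydrofuran 12 (not isolated)
Conditions: AuCl(PPh3) (2 mol %), AgOSO2CF3 (2 mol %), THF, 0 °C → rt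
Reagents that add atoms: none
Why: Gold-catalysed 5-endo-dig addition of the C8 hydroxyl to the terminal alkyne carbon gives hydroxydihydrofuran 12, which loses water to aromatise (dehydrative cycloisomerisation of a 3-alkyne-1,2-diol to a furan).

Step 6
Reactants: 13 (furan); 14 (but-2-ynal)
Product: 16 methyl 3-[(1R,2R)-5-formyl-7-hydroxy-1,6-dimethyl-2-(prop-1-en-2-yl)-1,2,3,4-tetrahydronaphthalen-1-yl]propanoate, via 7-oxanorbornadiene cycloadduct 15 (not isolated)
Conditions: 14 (2 equiv), Me2AlCl (2.5 equiv), CH2Cl2, −78 → 0 °C; aq. potassium sodium tartrate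
Reagents that add atoms: none
Why: The Lewis acid-activated ynal and the furan diene (C8=C9–C11=C12) should combine in an asynchronous [4+2] cycloaddition in which the free, most nucleophilic furan α-carbon C12 bonds to the electrophilic β-carbon of the ynal (C13, bearing the methyl) and the alkylated α-carbon C8 bonds to the formyl-bearing carbon C14, giving 7-oxanorbornadiene 15; aluminium-assisted heterolysis of the C8–O bridge bond (tertiary, doubly allylic cation) and loss of H-12 then give the phenol with its hydroxyl on C12. The closest known reaction type is the Lewis acid-promoted furan–alkyne Diels–Alder reaction with isomerisation of the 7-oxanorbornadiene to a phenol. Ring C is closed by an intermolecular [4+2] cycloaddition that forms both C12–C13 and C14–C8. No new stereocentre survives: the two bridgehead centres of 15 are destroyed on aromatisation, so the facial course of the cycloaddition is immaterial, and C5 and C10 are untouched. The step needs regioselectivity, secured by the matching polarisation of furan (nucleophilic at unsubstituted C12) and ynal (electrophilic at C13) and by ionisation at the more substituted bridgehead C8, and chemoselectivity over the isopropenyl group, secured by the much higher nucleophilicity of the furan at low temperature while Me2AlCl scavenges adventitious protic acid.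

Step 7
Reactants: 16 (phenol aldehyde)
Product: 17 methyl 3-[(1R,2R)-5-ethenyl-7-hydroxy-1,6-dimethyl-2-(prop-1-en-2-yl)-1,2,3,4-tetrahydronaphthalen-1-yl]propanoate
Conditions: Ph3PCH3Br (3 equiv), KOC(CH3)3 (3.3 equiv), THF, 0 °C → rt; H2O
Reagents that add atoms: methyltriphenylphosphonium bromide, C[P+](c1ccccc1)(c1ccccc1)c1ccccc1.[Br-]
Why: Wittig methylenation of the aryl aldehyde; the excess base first forms the phenoxide, which should not interfere, and the methyl ester should not react with the non-stabilised ylide at this temperature.

Step 8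
Reactants: 17 (vinyl phenol)
Product: 18 trigonochinene C, methyl 3-[(1R,2R,4aR)-5-ethenyl-4a-hydroperoxy-1,6-dimethyl-7-oxo-2-(prop-1-en-2-yl)-1,2,3,4,4a,7-hexahydronaphthalen-1-yl]propanoate
Conditions: O2 (1 atm), 5,10,15,20-tetraphenylporphyrin (1 mol %), visible light, CH2Cl2–MeOH, −20 °C
Reagents that add atoms: dioxygen, O=O
Why: Singlet oxygen adds to the electron-rich phenol at C8, para to the hydroxyl, with transfer of the phenolic hydrogen (para-hydroperoxidation of a 4-alkylphenol to a 4-hydroperoxycyclohexa-2,5-dienone); the C8 centre should be set by attack on the arene face anti to the pseudoaxial propanoate chain on C10 (the larger C10 substituent avoids peri strain with H-11), that is syn to the C10 methyl as required, and the phenol should react much faster than the isopropenyl and the twisted vinyl groups.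

Compound list
1 | 2-methylcyclohex-2-en-1-one | CC1=CCCCC1=O | starting material
2 | isopropenylmagnesium bromide | C=C(C)[Mg]Br | starting material
3 | bromomagnesium (3R)-2-methyl-3-(prop-1-en-2-yl)cyclohex-1-en-1-olate (not isolated) | CC1=C(O[Mg]Br)CCC[C@@H]1C(C)=C | intermediate
4 | trimethyl{[(3R)-2-methyl-3-(prop-1-en-2-yl)cyclohex-1-en-1-yl]oxy}silane | CC1=C(O[Si](C)(C)C)CCC[C@@H]1C(C)=C | intermediate
5 | methyl acrylate | C=CC(=O)OC | starting material
6 | lithium (3R)-2-methyl-3-(prop-1-en-2-yl)cyclohex-1-en-1-olate (not isolated) | CC1=C(O[Li])CCC[C@@H]1C(C)=C | intermediate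
7 | methyl 3-[(1R,6R)-1-methyl-2-oxo-6-(prop-1-en-2-yl)cyclohexyl]propanoate | O=C1CCC[C@H](C(C)=C)[C@@]1(C)CCC(=O)OC | intermediate
8 | potassium enolate of 7 at C8/C9 (not isolated) | [K+].[O-]C1=CCC[C@H](C(C)=C)[C@@]1(C)CCC(=O)OC | intermediate
9 | methyl 3-[(1R,6R)-3-hydroxy-1-methyl-2-oxo-6-(prop-1-en-2-yl)cyclohexyl]propanoate (C8 epimers, carbinol centre undefined) | O=C1C(O)CC[C@H](C(C)=C)[C@@]1(C)CCC(=O)OC | intermediate
10 | ethynylmagnesium bromide | C#C[Mg]Br | starting material
11 | methyl 3-[(1R,6R)-2-ethynyl-2,3-dihydroxy-1-methyl-6-(prop-1-en-2-yl)cyclohexyl]propanoate (C8 and C9 undefined) | C#CC1(O)C(O)CC[C@H](C(C)=C)[C@@]1(C)CCC(=O)OC | intermediate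
12 | methyl 3-[(4R,5R)-3a-hydroxy-4-methyl-5-(prop-1-en-2-yl)-3a,4,5,6,7,7a-hexahydro-1-benzofuran-4-yl]propanoate (not isolated, ring-fusion centres undefined) | OC12C=COC1CC[C@H](C(C)=C)[C@@]2(C)CCC(=O)OC | intermediate
13 | methyl 3-[(4R,5R)-4-methyl-5-(prop-1-en-2-yl)-4,5,6,7-tetrahydro-1-benzofuran-4-yl]propanoate | o1ccc2c1CC[C@H](C(C)=C)[C@@]2(C)CCC(=O)OC | intermediate
14 | but-2-ynal | CC#CC=O | starting material
15 | 7-oxanorbornadiene cycloadduct of 13 and 14: oxygen bridging C8 and C12, formyl on C14, methyl on C13 (not isolated, either facial isomer) | O=CC1=C(C)C2C=C3C1(O2)CC[C@H](C(C)=C)[C@@]3(C)CCC(=O)OC | intermediate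
16 | methyl 3-[(1R,2R)-5-formyl-7-hydroxy-1,6-dimethyl-2-(prop-1-en-2-yl)-1,2,3,4-tetrahydronaphthalen-1-yl]propanoate | O=Cc1c(C)c(O)cc2c1CC[C@H](C(C)=C)[C@@]2(C)CCC(=O)OC | intermediate
17 | methyl 3-[(1R,2R)-5-ethenyl-7-hydroxy-1,6-dimethyl-2-(prop-1-en-2-yl)-1,2,3,4-tetrahydronaphthalen-1-yl]propanoate | C=Cc1c(C)c(O)cc2c1CC[C@H](C(C)=C)[C@@]2(C)CCC(=O)OC | intermediate
18 | trigonochinene C | C=CC1=C(C)C(=O)C=C2[C@]1(OO)CC[C@H](C(=C)C)[C@@]2(C)CCC(=O)OC | target

Total step count: 8. Longest linear sequence: 8 steps (1 → 18).

Steps most likely to fail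

Step 6. The Lewis acid complex of the ynal may be intercepted by the furan in a Friedel–Crafts sense (conjugate or carbonyl addition at C12 followed by rearomatisation of the furan) instead of closing the ring, and the acid may degrade the furan or the isopropenyl group. The fallback sets out from furan 13 and comes back at cycloadduct 15, and from there at phenol 16. It replaces the alkyne by an alkene dienophile of the same polarity. Crotonaldehyde is brominated (Br2, CH2Cl2, 0 °C) to 2,3-dibromobutanal F1 and dehydrobrominated with Et3N to (Z)-2-bromobut-2-enal F2, a more reactive dienophile than the ynal. Its cycloaddition to 13 (BF3·OEt2 cat., CH2Cl2, −78 °C) should give the bromo-oxanorbornene F3 with the same orientation (C12–C13 and C14–C8). DBU then removes HBr to give 15, which is opened to 16 with catalytic CF3CO2H.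

Step 8. Singlet oxygen may approach C8 from both faces of the arene, because both half-chairs of ring B are accessible, and slow ene oxidation of the isopropenyl group may set in on prolonged irradiation. The fallback sets out from 17 (through its photooxygenation mixture) and comes back at 17. The reaction is stopped at partial conversion and the C8-epimeric 8-epi-hydroperoxide F4 is separated by chromatography. Zn dust in AcOH (O–O cleavage, then reductive aromatisation of the resulting p-quinol) should return it to phenol 17 for another pass. The required isomer is thus accumulated by separation and recycling rather than by a single selective oxidation.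

Step 1. Enantioselectivity may be low, because alkenyl Grignard reagents and α-substituted enones are demanding partners in copper-catalysed conjugate addition, and 1,2-addition may compete. The fallback sets out from 7 of insufficient enantiomeric purity (in the limit from ligand-free step 1) and comes back at 7. LiOH hydrolysis gives keto acid F5. Crystallisation with (R)-1-phenylethylamine should give the diastereomerically pure (R)-1-phenylethylammonium salt F6 of the (1R,6R) acid (the acid is recovered from the mother liquor instead if its salt proves the more soluble one). Aqueous HCl liberates the enantiopure acid, and MeI/K2CO3 in DMF re-forms 7.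

Further compounds
F1 | step 6 | 2,3-dibromobutanal (stereocentres undefined) | CC(Br)C(Br)C=O
F2 | step 6 | (Z)-2-bromobut-2-enal | C/C=C(\Br)C=O
F3 | step 6 | bromo-oxanorbornene cycloadduct of 13 and F2: oxygen bridging C8 and C12, bromine and formyl on C14, methyl on C13 (new centres undefined) | O=CC1(Br)C(C)C2C=C3C1(O2)CC[C@H](C(C)=C)[C@@]3(C)CCC(=O)OC
F4 | step 8 | C8 epimer of 18, methyl 3-[(1R,2R,4aS)-5-ethenyl-4a-hydroperoxy-1,6-dimethyl-7-oxo-2-(prop-1-en-2-yl)-1,2,3,4,4a,7-hexahydronaphthalen-1-yl]propanoate | C=CC1=C(C)C(=O)C=C2[C@@]1(OO)CC[C@H](C(=C)C)[C@@]2(C)CCC(=O)OC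
F5 | step 1 | 3-[(1R,6R)-1-methyl-2-oxo-6-(prop-1-en-2-yl)cyclohexyl]propanoic acid | O=C1CCC[C@H](C(C)=C)[C@@]1(C)CCC(=O)O
F6 | step 1 | (R)-1-phenylethylammonium 3-[(1R,6R)-1-methyl-2-oxo-6-(prop-1-en-2-yl)cyclohexyl]propanoate | O=C1CCC[C@H](C(C)=C)[C@@]1(C)CCC(=O)[O-].C[C@@H]([NH3+])c1ccccc1
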